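Retrosynthetic cuts, in order: the C6–O bond and the C17 oxidation level (last ring-B oxidations); C12–C13 (chain joined by sp3–sp2 coupling); 9-H/C11=C12 (reductive transposition of a C9=C11 alkylidene built on a C9 ketone); ring A at C1–C2 and C3–C4, which releases C2–C3 as acrolein; finally C10–C1 and C10–C20.
Enabling feature: ring A (C1–C5, C10) carries no functional group. C4 is a gem-dimethyl quaternary carbon on C5, so it corresponds to the tertiary radical of an isopropenyl group. C1 sits on the quaternary C10, so it can be a non-enolisable aldehyde. The two are 1,4-related and trans-diequatorial on ring B, so a two-carbon radical acceptor that becomes an enolate can bridge them.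
Forward order: ring B is the carvone ring (C17 = carvone CH3, C9 = C=O, C10 = α′-carbon, C4/C18/C19 = isopropenyl). Ring A is annulated onto it in one step. The helpers (1-OH, 2-CHO) leave by dehydration, decarbonylation and diimide reduction. Then C9 is set, the chain is coupled, and C17 and C6 are oxidised.
Stereochemistry: C5 comes from (S)-carvone. C10 is set by electrophile attack anti to the isopropenyl group. 9-H and 6-OH are delivered anti to the axial C20 methyl. 13E comes from anti-hydroiodination followed by retention in the coupling.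

Key step: step 5

Remark (numbering): labdane numbering of the target is used for every compound. "Me face" is the face of ring B that carries C20. In the target, C11 lies on the Me face, and 5-H, 9-H and 6-OH lie on the opposite face (ent-labdane series; 5R,6R,9S,10S,13E).
Remark (assumption): the C9=C11 compounds 6, 7, 9–17 are drawn as E isomers (ester or CH2X turned away from C10), and 10 and 11 as the cis C1/C2 isomers. The other isomers would converge at 18 and 12 respectively.

Step 1
Reactants: 1 (S)-(+)-carvone
Product: 2 6-methylcarvone (C10 epimers; trans isomer drawn)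
Conditions: LDA, THF, −78 °C; MeI, −78 → 0 °C
Reagents that add atoms: iodomethane, CI
Why: Kinetic α′-deprotonation of the cross-conjugated enone and SN2 methylation (enolate alkylation) bring in C20; the C10 configuration formed here does not matter because C10 is planarised again in step 2.

Step 2
Reactants: 2 6-methylcarvone
Product: 4 (5R,6S)-6-(dimethoxymethyl)-2,6-dimethyl-5-(prop-1-en-2-yl)cyclohex-2-en-1-one, via silyl dienol ether 3 (not isolated)
Conditions: LDA, THF, −78 °C; TMSCl; solvent switch; HC(OMe)3, TMSOTf (10 mol %), CH2Cl2, −78 °C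
Reagents that add atoms: trimethyl orthoformate, COC(OC)OC; chlorotrimethylsilane, C[Si](C)(C)Cl (its atoms stay only in 3)
Why: The Mukaiyama-type reaction of the cross-conjugated enol silane with the small dimethoxycarbenium ion should occur at C10 anti to the neighbouring C5 isopropenyl group, which sets quaternary C10 with the masked formyl carbon C1 trans and C20 cis to isopropenyl.

Step 3
Reactants: 4 keto acetal
Product: 5 C9 ethoxyethynyl carbinol of 4 (alkynyl drawn trans to C20)
Conditions: ethoxyacetylene, n-BuLi, THF, −78 °C; then 4, −78 → 0 °C; H2O quench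
Reagents that add atoms: ethoxyacetylene, C#COCC
Why: 1,2-Addition of the slim lithium alkynylide to the hindered enone carbonyl, which has no α-hydrogen, forms C9–C11; the carbinol centre is erased in step 4.

Step 4
Reactants: 5 ethoxyethynyl carbinol
Product: 7 ethyl (E)-2-[(5R,6R)-6-formyl-2,6-dimethyl-5-(prop-1-en-2-yl)cyclohex-2-en-1-ylidene]acetate, via acetal dienoate 6 (not isolated)
Conditions: Sc(OTf)3 (5 mol %), EtOH/CH2Cl2, rt; then 1 M aq HCl, THF, rt
Reagents that add atoms: water, O
Why: The Meyer–Schuster rearrangement of an ethoxyalkynyl carbinol is the standard olefination for ketones too hindered for a Horner–Wadsworth–Emmons reaction, and dilute acid then hydrolyses the acetal to the non-enolisable C1 aldehyde.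

Step 5
Reactants: 7 aldehyde dienoate; 8 acrolein
Product: 10 ethyl (E)-2-formyl-1-hydroxy-ent-13,14,15,16-tetranorlabda-7,9(11)-dien-12-oate, via iron enolate 9 (not isolated)
Conditions: Fe(acac)3 (20 mol %), Ph(i-PrO)SiH2 (2 equiv), i-PrOH (3 equiv), 8 (3 equiv, slow addition), 1,2-DCE, degassed, 0 °C → rt
Reagents that add atoms: none
Why: An iron hydride formed from Fe(acac)3 and the silane transfers a hydrogen atom to the CH2 terminus of the isopropenyl group, the nucleophilic tertiary C4 radical adds to the β-carbon of acrolein (C3–C4 bond, Giese step), Fe(II) reduces the α-formyl radical to iron enolate 9, and its α-carbon attacks the C1 aldehyde (C1–C2 bond). The closest known reaction type is the MHAT-initiated radical–polar crossover annulation of an alkenyl aldehyde with an enal or enone (reductive Giese/aldol cascade). Ring A closes as a 6-(enolexo)-exo-trig aldol through a chair in which the C5–C4 and C10–C1 bonds are both equatorial on ring B, so the trans ring fusion is inherited from C5 and C10 and no fusion centre is touched. C4 becomes quaternary but is not stereogenic, while the new centres C1 and C2 are expected cis (axial 1-OH opposite C20, equatorial 2-CHO) from the chelated Z-enolate, and both are erased in steps 6–8. The step needs hydrogen-atom transfer at the isopropenyl group only, which is secured because the other two C=C bonds are trisubstituted and part of an electron-poor dienoate, and it needs intermolecular capture by acrolein, which is secured because every internal acceptor position would close a four-membered ring. The aldehyde cannot enolise (C10 quaternary) and C9 is an alkylidene, not a ketone, so neither self-aldol nor deformylation of a β-dicarbonyl unit should compete.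

Step 6
Reactants: 10 aldol
Product: 12 ethyl (E)-2-formyl-ent-13,14,15,16-tetranorlabda-1,7,9(11)-trien-12-oate, via mesylate 11 (not isolated)
Conditions: MsCl, Et3N, CH2Cl2, 0 °C; then DBU, rt
Reagents that add atoms: methanesulfonyl chloride, CS(=O)(=O)Cl (its atoms stay only in 11)
Why: Mesylation and E1cB elimination through the acidic 2-H (aldol dehydration) should work for any C1/C2 diastereomer and removes the first helper, the 1-OH group.

Step 7
Reactants: 12 ring-A enal
Product: 13 ethyl (E)-ent-13,14,15,16-tetranorlabda-1,7,9(11)-trien-12-oate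
Conditions: RhCl(PPh3)3 (1.1 equiv), PhCN, 140 °C
Reagents that add atoms: none
Why: Tsuji–Wilkinson decarbonylation (Rh insertion into the formyl C–H, CO extrusion, reductive elimination with the alkene kept in place) removes the second helper, and no terminal alkene is present that a rhodium hydride could isomerise.

Step 8
Reactants: 13 triene ester
Product: 14 ethyl (E)-ent-13,14,15,16-tetranorlabda-7,9(11)-dien-12-oate
Conditions: 2-nitrobenzenesulfonohydrazide (NBSH, excess), Et3N, CH2Cl2, rt
Reagents that add atoms: none
Why: Diimide reduction is governed by substitution, so the cis-disubstituted C1=C2 bond should be reduced in preference to the two hindered trisubstituted bonds of the dienoate.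

Step 9
Reactants: 14 dienoate
Product: 15 (E)-ent-13,14,15,16-tetranorlabda-7,9(11)-dien-12-ol
Conditions: DIBAL-H (2.5 equiv), CH2Cl2, −78 °C; Rochelle salt work-up
Reagents that add atoms: none
Why: 1,2-Reduction of the conjugated ester, the only reducible group present, gives the primary allylic alcohol.

Step 10
Reactants: 15 dienol
Product: 18 ent-13,14,15,16-tetranorlabda-7,11-diene (9-H opposite C20), via sulfonylhydrazine 16 (not isolated), via allylic diazene 17 (not isolated)
Conditions: PPh3, DEAD, NBSH (1.2 equiv), THF, −30 °C → rt
Reagents that add atoms: 2-nitrobenzenesulfonohydrazide, NNS(=O)(=O)c1ccccc1[N+](=O)[O-] (its atoms stay only in 16 and 17)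
Why: Mitsunobu displacement of the primary allylic alcohol, loss of sulfinic acid on warming and retro-ene loss of N2 (allylic diazene rearrangement, reductive 1,3-transposition) move the double bond to C11=C12 and should deliver H to C9 from the face opposite the axial C20 methyl, which sets C9 with the chain equatorial on the Me face.

Step 11
Reactants: 19 methyl 4-hydroxybut-2-ynoate
Product: 20 methyl (Z)-4-hydroxy-3-iodobut-2-enoate
Conditions: NaI, AcOH, 80 °C
Reagents that add atoms: sodium iodide, [Na+].[I-]
Why: Conjugate addition of iodide with trans protonation (anti-hydroiodination of an alkynoate) places iodine cis to the ester, and the CH2OH group, being trans to the ester, cannot lactonise.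

Step 12
Reactants: 18 vinyl decalin; 20 iodo enoate
Product: 22 methyl (13E)-16-hydroxy-ent-labda-7,13-dien-15-oate, via B-alkyl-9-BBN 21 (not isolated)
Conditions: 9-BBN-H, THF, rt; then 20, PdCl2(dppf) (5 mol %), AsPh3, Cs2CO3, DMF/H2O, rt
Reagents that add atoms: 9-borabicyclo[3.3.1]nonane, [H]B1C2CCCC1CCC2 (its atoms stay only in 21)
Why: 9-BBN should add only to the monosubstituted vinyl group (boron on C12), and the B-alkyl Suzuki–Miyaura coupling retains the iodoalkene geometry, so the chain ends up cis to CO2Me (13E).

Step 13
Reactants: 22 hydroxy ester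
Product: 23 methyl (13E)-16-formyloxy-ent-labda-7,13-dien-15-oate
Conditions: HCO2H, DCC, DMAP (cat.), CH2Cl2, 0 °C
Reagents that add atoms: formic acid, OC=O
Why: Steglich-type esterification formylates the only hydroxyl group in the molecule.

Step 14
Reactants: 23 formate
Product: 24 methyl (13E)-16-formyloxy-17-oxo-ent-labda-7,13-dien-15-oate
Conditions: SeO2, 1,4-dioxane, 80 °C
Reagents that add atoms: selenium dioxide, O=[Se]=O
Why: In the Riley oxidation (ene reaction, then [2,3]-shift) oxygen goes to a substituent of the more substituted alkene carbon C8, where the C17 methyl is preferred over the hindered 9-H methine, and the enoate double bond is too electron-poor to react.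

Step 15
Reactants: 24 enal
Product: 25 17-O-triethylsilyl 6,8(17)-dienol ether of 24
Conditions: TESOTf (1.2 equiv), Et3N, CH2Cl2, −78 → 0 °C
Reagents that add atoms: triethylsilyl triflate, CC[Si](CC)(CC)OS(=O)(=O)C(F)(F)F
Why: Soft enolisation (O-silylation of the most Lewis-basic carbonyl, then γ-deprotonation) can only remove a C6 hydrogen, the sole position in vinylogous conjugation with the aldehyde; 9-H is not touched.

Step 16
Reactants: 25 silyl dienol ether
Product: 27 methyl (13E)-16-formyloxy-6-hydroxy-17-oxo-ent-labda-7,13-dien-15-oate (target), via epoxide 26 (not isolated)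
Conditions: dimethyldioxirane (acetone solution), CH2Cl2, −40 °C; then THF/H2O/AcOH, 0 °C
Reagents that add atoms: dimethyldioxirane, CC1(C)OO1
Why: In the vinylogous Rubottom oxidation the terminal C6=C7 bond of the electron-rich silyloxy diene should be epoxidised from the face opposite the axial C20 and C4 methyl groups, and push–pull opening of 26 with loss of silicon restores the 7-en-17-al and leaves 6-OH trans to C20.

Compound list
1 | (S)-(+)-carvone | CC1=CC[C@@H](CC1=O)C(C)=C | starting material
2 | 6-methylcarvone, (5S)-2,6-dimethyl-5-(prop-1-en-2-yl)cyclohex-2-en-1-one (trans epimer drawn) | CC1=CC[C@H](C(C)=C)[C@@H](C)C1=O | intermediate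
3 | trimethylsilyl cross-conjugated dienol ether of 2 | CC1=CC[C@H](C(C)=C)C(C)=C1O[Si](C)(C)C | intermediate
4 | (5R,6S)-6-(dimethoxymethyl)-2,6-dimethyl-5-(prop-1-en-2-yl)cyclohex-2-en-1-one (C1 trans, C20 cis to isopropenyl) | CC1=CC[C@H](C(C)=C)[C@@](C)(C(OC)OC)C1=O | intermediate
5 | C9 ethoxyethynyl carbinol of 4 | CCOC#C[C@@]1(O)C(C)=CC[C@H](C(C)=C)[C@@]1(C)C(OC)OC | intermediate
6 | ethyl (E)-2-[6-(dimethoxymethyl)-2,6-dimethyl-5-(prop-1-en-2-yl)cyclohex-2-en-1-ylidene]acetate | CCOC(=O)/C=C1\C(C)=CC[C@H](C(C)=C)[C@@]1(C)C(OC)OC | intermediate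
7 | ethyl (E)-2-[(5R,6R)-6-formyl-2,6-dimethyl-5-(prop-1-en-2-yl)cyclohex-2-en-1-ylidene]acetate | CCOC(=O)/C=C1\C(C)=CC[C@H](C(C)=C)[C@@]1(C)C=O | intermediate
8 | acrolein | C=CC=O | starting material
9 | iron(III) enolate after the Giese step (drawn as the Z-enolate without the metal) | CCOC(=O)/C=C1\C(C)=CC[C@H](C(C)(C)C/C=C\[O-])[C@@]1(C)C=O | intermediate
10 | ethyl (E)-2-formyl-1-hydroxy-ent-13,14,15,16-tetranorlabda-7,9(11)-dien-12-oate (trans-fused; 1-OH axial opposite C20, 2-CHO equatorial) | CCOC(=O)/C=C1\C(C)=CC[C@@H]2C(C)(C)C[C@@H](C=O)[C@@H](O)[C@@]12C | intermediate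
11 | 1-O-mesylate of 10 | CCOC(=O)/C=C1\C(C)=CC[C@@H]2C(C)(C)C[C@@H](C=O)[C@@H](OS(C)(=O)=O)[C@@]12C | intermediate
12 | ethyl (E)-2-formyl-ent-13,14,15,16-tetranorlabda-1,7,9(11)-trien-12-oate | CCOC(=O)/C=C1\C(C)=CC[C@@H]2C(C)(C)CC(C=O)=C[C@@]12C | intermediate
13 | ethyl (E)-ent-13,14,15,16-tetranorlabda-1,7,9(11)-trien-12-oate | CCOC(=O)/C=C1\C(C)=CC[C@@H]2C(C)(C)CC=C[C@@]12C | intermediate
14 | ethyl (E)-ent-13,14,15,16-tetranorlabda-7,9(11)-dien-12-oate | CCOC(=O)/C=C1\C(C)=CC[C@@H]2C(C)(C)CCC[C@@]12C | intermediate
15 | (E)-ent-13,14,15,16-tetranorlabda-7,9(11)-dien-12-ol | OC/C=C1\C(C)=CC[C@@H]2C(C)(C)CCC[C@@]12C | intermediate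
16 | N-(C12-allyl)-N-(2-nitrophenylsulfonyl)hydrazine | NN(C/C=C1\C(C)=CC[C@@H]2C(C)(C)CCC[C@@]12C)S(=O)(=O)c1ccccc1[N+](=O)[O-] | intermediate
17 | C12 allylic diazene | N=NC/C=C1\C(C)=CC[C@@H]2C(C)(C)CCC[C@@]12C | intermediate
18 | ent-13,14,15,16-tetranorlabda-7,11-diene (9-H opposite C20) | C=C[C@@H]1C(C)=CC[C@@H]2C(C)(C)CCC[C@@]12C | intermediate
19 | methyl 4-hydroxybut-2-ynoate | COC(=O)C#CCO | starting material
20 | methyl (Z)-4-hydroxy-3-iodobut-2-enoate | COC(=O)/C=C(\I)CO | intermediate
21 | C12 B-alkyl-9-BBN from 18 | C(C[C@@H]1C(C)=CC[C@@H]2C(C)(C)CCC[C@@]12C)B1C2CCCC1CCC2 | intermediate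
22 | methyl (13E)-16-hydroxy-ent-labda-7,13-dien-15-oate | COC(=O)/C=C(\CC[C@@H]1C(C)=CC[C@@H]2C(C)(C)CCC[C@@]12C)CO | intermediate
23 | methyl (13E)-16-formyloxy-ent-labda-7,13-dien-15-oate | COC(=O)/C=C(\CC[C@@H]1C(C)=CC[C@@H]2C(C)(C)CCC[C@@]12C)COC=O | intermediate
24 | methyl (13E)-16-formyloxy-17-oxo-ent-labda-7,13-dien-15-oate | COC(=O)/C=C(\CC[C@@H]1C(C=O)=CC[C@@H]2C(C)(C)CCC[C@@]12C)COC=O | intermediate
25 | 17-O-triethylsilyl 6,8(17)-dienol ether of 24 | COC(=O)/C=C(\CC[C@@H]1/C(=C\O[Si](CC)(CC)CC)C=C[C@@H]2C(C)(C)CCC[C@@]12C)COC=O | intermediate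
26 | 6,7-epoxide of 25 (oxygen opposite C20) | COC(=O)/C=C(\CC[C@@H]1/C(=C\O[Si](CC)(CC)CC)[C@H]2O[C@H]2[C@@H]3C(C)(C)CCC[C@@]13C)COC=O | intermediate
27 | methyl (13E)-16-formyloxy-6-hydroxy-17-oxo-ent-labda-7,13-dien-15-oate (5R,6R,9S,10S), CNP0134813.1 | COC(=O)/C=C(\CC[C@@H]1C(C=O)=C[C@@H](O)[C@@H]2C(C)(C)CCC[C@@]12C)COC=O | target

Total step count: 16. Longest linear sequence: 15 (steps 1–10 and 12–16, from (S)-carvone).

Steps most likely to fail

Step 5. The iron enolate may be protonated before it reaches the hindered C1 aldehyde, or acrolein may be consumed by oligomerisation, so the cascade stops after the first bond. The fallback separates the two bond formations. It sets out from 7. A reductive olefin coupling with acrolein in ethanol (Fe(acac)3, PhSiH3) is allowed to end at the open dialdehyde ethyl (E)-2-[6-formyl-2,6-dimethyl-5-(2-methyl-5-oxopentan-2-yl)cyclohex-2-en-1-ylidene]acetate F1. An amine-salt-catalysed 6-enolexo aldol condensation (Bn2NH·TFA, toluene), in which only the new aldehyde can enolise, then closes C1–C2 with loss of water. The route is rejoined at 12, so steps 5 and 6 are both replaced.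

Step 10. The flexible retro-ene transition state may show poor facial selectivity at C9, or the activated dienol may eliminate or react in the SN2′ sense during the Mitsunobu stage. The fallback sets out from 15, which is converted (ClCO2Me, pyridine) into the allylic carbonate methyl (E)-ent-13,14,15,16-tetranorlabda-7,9(11)-dien-12-yl carbonate F2. Palladium-catalysed formate hydrogenolysis (Pd2(dba)3, PBu3, HCO2H/Et3N, THF) follows. The bulky π-allylpalladium unit should form on the face opposite C20 and pass hydride from the metal to the more substituted terminus C9. This gives the terminal alkene and rejoins the route at 18.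

Step 14. Competing hydroxylation at the 9-H methine, or a stop at the allylic-alcohol level followed by decomposition on prolonged heating, may erode the oxidation of C17. The fallback sets out from 23. Ene-type allylic chlorination (NCS, cat. PhSeCl, MeCN) should give the transposed chloride methyl (13E)-7-chloro-16-formyloxy-ent-labda-8(17),13-dien-15-oate F3. Silver-assisted Kornblum oxidation (AgBF4, DMSO; then Et3N) follows. The allyl cation is captured by DMSO at the unhindered primary terminus C17, and the alkoxysulfonium salt collapses to the enal. The route is rejoined at 24.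

Further compounds
F1 | step 5 | ethyl (E)-2-[6-formyl-2,6-dimethyl-5-(2-methyl-5-oxopentan-2-yl)cyclohex-2-en-1-ylidene]acetate | CCOC(=O)/C=C1\C(C)=CC[C@H](C(C)(C)CCC=O)[C@@]1(C)C=O
F2 | step 10 | methyl (E)-ent-13,14,15,16-tetranorlabda-7,9(11)-dien-12-yl carbonate | COC(=O)OC/C=C1\C(C)=CC[C@@H]2C(C)(C)CCC[C@@]12C
F3 | step 14 | methyl (13E)-7-chloro-16-formyloxy-ent-labda-8(17),13-dien-15-oate | COC(=O)/C=C(\CC[C@@H]1C(=C)[C@@H](Cl)C[C@@H]2C(C)(C)CCC[C@@]12C)COC=O
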